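With the chain numbered C1 (ester carbonyl) to C20 (CHBr), the trans-2,5-disubstituted oxolane (O, C5–C8) carries an exocyclic methylene C4 on C5, the imprint of an alkene oxypalladation. The route therefore rests on a palladium-catalysed carboetherification that forms O–C5 and C3–C4 in one operation, closing the ring, setting C5 trans to C8 and attaching a masked ester arm. Its precursor is (2S)-1-(benzyloxy)hex-5-en-2-ol, from a glycidyl ether, combined with an (E)-3-bromoallyl silyl ether. Afterwards C9 becomes the alkyne, C1 the methyl ester, and a separately built (1E,7Z,9E)-bromo-iodo-triene is joined by an iodide-selective Sonogashira coupling.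

Key step: step 3

Remark: locants C1–C20 follow the target chain throughout; tert-butyldimethyl(prop-2-yn-1-yloxy)silane, hept-6-yn-1-ol and Cp2Zr(H)Cl are taken as catalogue items.

Step 1
Reactants: 1 (S)-benzyl glycidyl ether [(2S)-2-[(benzyloxy)methyl]oxirane]; 2 allylmagnesium bromide
Product: 3 (2S)-1-(benzyloxy)hex-5-en-2-ol
Conditions: CuI (10 mol%), THF, −40 to 0 °C; then H2O/aq NH4Cl
Reagents that add atoms: none
Why: Copper-catalysed Grignard opening of a terminal epoxide is an SN2 attack at the unsubstituted carbon, so the future C8 stereocentre is carried over untouched from 1 and the γ-hydroxy terminal alkene results in one step.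

Step 2
Reactants: 4 tert-butyldimethyl(prop-2-yn-1-yloxy)silane
Product: 6 (E)-(3-bromoallyloxy)(tert-butyl)dimethylsilane, via alkenyl-Zr(Cl)Cp2 complex 5 (not isolated)
Conditions: Cp2Zr(H)Cl (1.2 equiv), CH2Cl2, rt; then NBS, 0 °C
Reagents that add atoms: N-bromosuccinimide, O=C1CCC(=O)N1Br
Why: Schwartz hydrozirconation adds Zr–H syn and anti-Markovnikov across the terminal alkyne, and bromodemetalation of the C–Zr bond with NBS retains geometry, so the (E)-alkenyl bromide should result.

Step 3
Reactants: 3 (2S)-1-(benzyloxy)hex-5-en-2-ol; 6 (E)-(3-bromoallyloxy)(tert-butyl)dimethylsilane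
Product: 8 (2S,5S)-2-[(benzyloxy)methyl]-5-[(2E)-4-(tert-butyldimethylsilyloxy)but-2-en-1-yl]oxolane (2,5-trans), via sodium alkoxide 7 (not isolated)
Conditions: Pd2(dba)3 (2 mol%), DPE-Phos (4 mol%), NaOtBu (2 equiv), 6 (2 equiv), THF, 65 °C
Reagents that add atoms: none
Why: Zerovalent palladium ligated by DPE-Phos inserts into the C–Br bond of 6, sodium alkoxide 7 displaces bromide to give a divalent palladium alkenyl alkoxide, the tethered terminal alkene inserts syn into the Pd–O bond to form O–C5, and C(sp3)–C(sp2) reductive elimination then forms C3–C4. The closest known reaction type is the palladium-catalysed carboetherification of γ-hydroxy terminal alkenes with aryl or alkenyl bromides, which converts secondary alcohols of this kind into trans-2,5-disubstituted tetrahydrofurans. The oxolane closes in a 5-exo-trig mode through this intramolecular syn-oxypalladation. The new stereocentre C5 is controlled by the existing C8 centre, because in the organised cyclic insertion transition state the CH2OBn group sits pseudoequatorial and the C4 methylene ends up trans to it. The step needs 2,5-trans diastereoselectivity and suppression of β-hydride loss from the palladium alkoxide and from the alkylpalladium intermediate; the single substituent on the carbinol carbon secures the former and the wide-bite-angle bisphosphine, which speeds reductive elimination, the latter. The E geometry of the alkenyl unit is retained but is of no consequence, since that alkene is hydrogenated in step 4, and the benzyl and silyl ethers are inert to the alkoxide base.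

Step 4
Reactants: 8 (2S,5S)-2-[(benzyloxy)methyl]-5-[(2E)-4-(tert-butyldimethylsilyloxy)but-2-en-1-yl]oxolane
Product: 9 [(2S,5R)-5-[4-(tert-butyldimethylsilyloxy)butyl]oxolan-2-yl]methanol
Conditions: H2 (1 atm), 10% Pd/C, EtOAc, rt
Reagents that add atoms: none
Why: Heterogeneous catalytic hydrogenation saturates the C2=C3 alkene and then hydrogenolyses the benzyl ether, while the silyl ether is stable in a non-alcoholic solvent and no stereocentre is touched (the C5 descriptor becomes R only through a change in priority ranking).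

Step 5
Reactants: 9 [(2S,5R)-5-[4-(tert-butyldimethylsilyloxy)butyl]oxolan-2-yl]methanol
Product: 10 (2S,5R)-5-[4-(tert-butyldimethylsilyloxy)butyl]oxolane-2-carbaldehyde
Conditions: Dess–Martin periodinane, NaHCO3, CH2Cl2, 0 °C to rt; used crude
Reagents that add atoms: none
Why: Dess–Martin oxidation takes the primary alcohol to the aldehyde under buffered, non-enolising conditions, so the α-alkoxy centre C8 should keep its configuration.

Step 6
Reactants: 10 (2S,5R)-5-[4-(tert-butyldimethylsilyloxy)butyl]oxolane-2-carbaldehyde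
Product: 11 tert-butyl{4-[(2R,5S)-5-ethynyloxolan-2-yl]butoxy}dimethylsilane
Conditions: dimethyl (1-diazo-2-oxopropyl)phosphonate, K2CO3, MeOH, 0 °C to rt
Reagents that add atoms: dimethyl (1-diazo-2-oxopropyl)phosphonate, COP(=O)(OC)C(=[N+]=[N-])C(C)=O
Why: In the Ohira–Bestmann variant of the Seyferth–Gilbert homologation the diazomethylphosphonate anion adds to the aldehyde, and loss of phosphate and dinitrogen with a 1,2-hydrogen shift gives the terminal alkyne C9≡C10 under mild carbonate conditions that tetrahydrofuran-2-carbaldehydes and primary silyl ethers normally tolerate.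

Step 7
Reactants: 11 tert-butyl{4-[(2R,5S)-5-ethynyloxolan-2-yl]butoxy}dimethylsilane
Product: 14 4-[(2R,5S)-5-ethynyloxolan-2-yl]butanoic acid, via alcohol 12 (not isolated), via aldehyde 13 (not isolated)
Conditions: CrO3, H2SO4, H2O, acetone, 0 °C to rt
Reagents that add atoms: water, O
Why: In this Jones oxidation the aqueous sulfuric acid cleaves the primary silyl ether and H2CrO4 oxidises the liberated alcohol through the aldehyde hydrate to the acid, while the terminal alkyne and the ring ether are inert at this temperature.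

Step 8
Reactants: 14 4-[(2R,5S)-5-ethynyloxolan-2-yl]butanoic acid
Product: 15 methyl 4-[(2R,5S)-5-ethynyloxolan-2-yl]butanoate
Conditions: Me3SiCHN2, MeOH/toluene (1:4), 0 °C to rt
Reagents that add atoms: trimethylsilyldiazomethane, C[Si](C)(C)C=[N+]=[N-]
Why: Methyl esterification of a carboxylic acid with trimethylsilyldiazomethane in methanol is fast and essentially neutral, so the alkyne C–H and both stereocentres are unaffected.

Step 9
Reactants: 16 propargyl alcohol (prop-2-yn-1-ol)
Product: 17 (E)-3-(tributylstannyl)prop-2-en-1-ol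
Conditions: Bu3SnH, AIBN (cat.), neat, 80 °C; chromatography
Reagents that add atoms: tributyltin hydride, CCCC[SnH](CCCC)CCCC
Why: Radical hydrostannation puts tin on the terminal alkyne carbon, and reversible stannyl-radical addition at 80 °C funnels the mixture towards the thermodynamically preferred (E)-alkenylstannane, which is separated from the minor isomers.

Step 10
Reactants: 17 (E)-3-(tributylstannyl)prop-2-en-1-ol
Product: 18 (E)-3-(tributylstannyl)prop-2-enal
Conditions: activated MnO2 (excess), CH2Cl2, rt
Reagents that add atoms: none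
Why: Activated MnO2 oxidises allylic alcohols selectively to enals under neutral conditions that leave the C–Sn bond and the E geometry intact.

Step 11
Reactants: 19 hept-6-yn-1-ol
Product: 20 7-bromohept-1-yne
Conditions: CBr4, PPh3, CH2Cl2, 0 °C
Reagents that add atoms: carbon tetrabromide, BrC(Br)(Br)Br
Why: Appel bromination converts the primary alcohol into the bromide by SN2 displacement of an alkoxyphosphonium ion without affecting the terminal alkyne.

Step 12
Reactants: 20 7-bromohept-1-yne
Product: 22 (E)-7-bromo-1-iodohept-1-ene, via alkenyl-Zr(Cl)Cp2 complex 21 (not isolated)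
Conditions: Cp2Zr(H)Cl (1.2 equiv), THF, rt; then I2, 0 °C
Reagents that add atoms: iodine, II
Why: Hydrozirconation gives the (E)-alkenylzirconium species by syn anti-Markovnikov addition, a primary alkyl bromide is tolerated, and iodinolysis of the C–Zr bond proceeds with retention to fix the C11=C12 geometry.

Step 13
Reactants: 22 (E)-7-bromo-1-iodohept-1-ene
Product: 23 [(6E)-7-iodohept-6-en-1-yl]triphenylphosphonium bromide
Conditions: PPh3, MeCN, 80 °C, dark
Reagents that add atoms: triphenylphosphine, c1ccc(cc1)P(c1ccccc1)c1ccccc1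
Why: SN2 quaternisation of triphenylphosphine by the primary alkyl bromide gives the phosphonium salt, and the alkenyl iodide cannot react in the absence of a transition metal.

Step 14
Reactants: 23 [(6E)-7-iodohept-6-en-1-yl]triphenylphosphonium bromide; 18 (E)-3-(tributylstannyl)prop-2-enal
Product: 25 tributyl[(1E,3Z,9E)-10-iododeca-1,3,9-trien-1-yl]stannane, via phosphonium ylide 24 (not isolated)
Conditions: NaN(SiMe3)2, THF, −78 °C; then 18, −78 °C to rt
Reagents that add atoms: none
Why: Wittig olefination with a non-stabilised ylide under lithium-free conditions passes through the kinetically favoured cis-oxaphosphetane and should give the Z alkene C17=C18, while the (E)-stannyl enal brings in C19=C20 unchanged and the (E)-alkenyl iodide, which lacks an anti-disposed β-hydrogen, resists the amide base at low temperature.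

Step 15
Reactants: 25 tributyl[(1E,3Z,9E)-10-iododeca-1,3,9-trien-1-yl]stannane
Product: 26 (1E,7Z,9E)-10-bromo-1-iododeca-1,7,9-triene
Conditions: NBS, MeCN, 0 °C, dark
Reagents that add atoms: N-bromosuccinimide, O=C1CCC(=O)N1Br
Why: Bromodestannylation is an ipso electrophilic substitution at the C–Sn bond that proceeds with retention of alkene geometry and is far faster than any reaction of NBS at the other alkenes or at the alkenyl iodide.

Step 16
Reactants: 15 methyl 4-[(2R,5S)-5-ethynyloxolan-2-yl]butanoate; 26 (1E,7Z,9E)-10-bromo-1-iododeca-1,7,9-triene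
Product: 27 methyl 4-[(2R,5S)-5-[(3E,9Z,11E)-12-bromododeca-3,9,11-trien-1-yn-1-yl]oxolan-2-yl]butanoate (target)
Conditions: Pd(PPh3)4 (5 mol%), CuI (10 mol%), iPr2NH, THF, 0 °C to rt, degassed, dark; 15 as limiting component
Reagents that add atoms: none
Why: Sonogashira coupling joins the terminal alkyne to the alkenyl iodide with retention of the E geometry, and oxidative addition of zerovalent palladium into C–I is much faster than into C–Br at or below room temperature, so the bromodiene should survive when the alkyne is limiting.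

Compound list

1 | (S)-benzyl glycidyl ether, (2S)-2-[(benzyloxy)methyl]oxirane | [C@@H]1(COCc2ccccc2)CO1 | starting material
2 | allylmagnesium bromide | C=CC[Mg]Br | starting material
3 | (2S)-1-(benzyloxy)hex-5-en-2-ol | C=CCC[C@@H](COCc1ccccc1)O | intermediate
4 | tert-butyldimethyl(prop-2-yn-1-yloxy)silane | C#CCO[Si](C)(C)C(C)(C)C | starting material
5 | chlorobis(cyclopentadienyl)[(E)-3-(tert-butyldimethylsilyloxy)prop-1-en-1-yl]zirconium, formed in the flask | CC(C)(C)[Si](C)(C)OC/C=C/[Zr](Cl)(C1C=CC=C1)C1C=CC=C1 | intermediate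
6 | (E)-(3-bromoallyloxy)(tert-butyl)dimethylsilane | Br/C=C/CO[Si](C)(C)C(C)(C)C | intermediate
7 | sodium (2S)-1-(benzyloxy)hex-5-en-2-olate, formed in the flask | C=CCC[C@@H](COCc1ccccc1)[O-].[Na+] | intermediate
8 | (2S,5S)-2-[(benzyloxy)methyl]-5-[(2E)-4-(tert-butyldimethylsilyloxy)but-2-en-1-yl]oxolane (2,5-trans) | CC(C)(C)[Si](C)(C)OC/C=C/C[C@@H]1CC[C@@H](COCc2ccccc2)O1 | intermediate
9 | [(2S,5R)-5-[4-(tert-butyldimethylsilyloxy)butyl]oxolan-2-yl]methanol | CC(C)(C)[Si](C)(C)OCCCC[C@@H]1CC[C@@H](CO)O1 | intermediate
10 | (2S,5R)-5-[4-(tert-butyldimethylsilyloxy)butyl]oxolane-2-carbaldehyde | CC(C)(C)[Si](C)(C)OCCCC[C@@H]1CC[C@@H](C=O)O1 | intermediate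
11 | tert-butyl{4-[(2R,5S)-5-ethynyloxolan-2-yl]butoxy}dimethylsilane | CC(C)(C)[Si](C)(C)OCCCC[C@@H]1CC[C@@H](C#C)O1 | intermediate
12 | 4-[(2R,5S)-5-ethynyloxolan-2-yl]butan-1-ol, formed in the flask | OCCCC[C@@H]1CC[C@@H](C#C)O1 | intermediate
13 | 4-[(2R,5S)-5-ethynyloxolan-2-yl]butanal, formed in the flask | O=CCCC[C@@H]1CC[C@@H](C#C)O1 | intermediate
14 | 4-[(2R,5S)-5-ethynyloxolan-2-yl]butanoic acid | OC(=O)CCC[C@@H]1CC[C@@H](C#C)O1 | intermediate
15 | methyl 4-[(2R,5S)-5-ethynyloxolan-2-yl]butanoate | COC(=O)CCC[C@@H]1CC[C@@H](C#C)O1 | intermediate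
16 | propargyl alcohol (prop-2-yn-1-ol) | C#CCO | starting material
17 | (E)-3-(tributylstannyl)prop-2-en-1-ol | CCCC[Sn](CCCC)(CCCC)/C=C/CO | intermediate
18 | (E)-3-(tributylstannyl)prop-2-enal | CCCC[Sn](CCCC)(CCCC)/C=C/C=O | intermediate
19 | hept-6-yn-1-ol | C#CCCCCCO | starting material
20 | 7-bromohept-1-yne | C#CCCCCCBr | intermediate
21 | chlorobis(cyclopentadienyl)[(E)-7-bromohept-1-en-1-yl]zirconium, formed in the flask | BrCCCCC/C=C/[Zr](Cl)(C1C=CC=C1)C1C=CC=C1 | intermediate
22 | (E)-7-bromo-1-iodohept-1-ene | I/C=C/CCCCCBr | intermediate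
23 | [(6E)-7-iodohept-6-en-1-yl]triphenylphosphonium bromide | I/C=C/CCCCC[P+](c1ccccc1)(c1ccccc1)c1ccccc1.[Br-] | intermediate
24 | [(6E)-7-iodohept-6-en-1-ylidene]triphenyl-λ5-phosphane, formed in the flask | I/C=C/CCCCC=P(c1ccccc1)(c1ccccc1)c1ccccc1 | intermediate
25 | tributyl[(1E,3Z,9E)-10-iododeca-1,3,9-trien-1-yl]stannane | CCCC[Sn](CCCC)(CCCC)/C=C/C=C\CCCC/C=C/I | intermediate
26 | (1E,7Z,9E)-10-bromo-1-iododeca-1,7,9-triene | I/C=C/CCCC/C=C\C=C\Br | intermediate
27 | methyl 4-[(2R,5S)-5-[(3E,9Z,11E)-12-bromododeca-3,9,11-trien-1-yn-1-yl]oxolan-2-yl]butanoate | COC(=O)CCC[C@@H]1CC[C@@H](C#C/C=C/CCCC/C=C\C=C\Br)O1 | target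

Total step count: 16.
Longest linear sequence: 8 steps (steps 1, 3, 4, 5, 6, 7, 8 and 16, from 1). The triene branch (steps 11–15) and the two short branches (step 2; steps 9–10) run in parallel.

Steps most likely to fail

Step 3 (carboetherification). The catalytic cycle may leak through β-hydride elimination from the palladium alkoxide (oxidising the carbinol), through Heck-type pathways after insertion, or through base-induced loss of HBr from the alkenyl bromide; the trans preference might also be eroded. The fallback separates ring closure from side-chain attachment. It sets out from 3: aerobic oxidative cyclisation under Mukaiyama conditions with Co(modp)2 [the divalent cobalt bis(1-morpholinocarbamoyl-4,4-dimethylpentane-1,3-dionate)], O2 and tBuOOH in iPrOH, a method known to give 2,5-trans rings from such pentenols, should give [(2S,5S)-5-[(benzyloxy)methyl]oxolan-2-yl]methanol F1. Treatment with Tf2O and 2,6-lutidine at −78 °C would give [(2S,5S)-5-[(benzyloxy)methyl]oxolan-2-yl]methyl trifluoromethanesulfonate F2. Displacement with lithium 3-(tert-butyldimethylsilyloxy)prop-1-yn-1-ide F3, made from 4 and n-BuLi in THF/DMPU, forms C3–C4 and should give tert-butyl({4-[(2S,5S)-5-[(benzyloxy)methyl]oxolan-2-yl]but-2-yn-1-yl}oxy)dimethylsilane F4. Hydrogenation under the conditions of step 4 saturates the alkyne and removes benzyl, and the fallback comes back to the route at 9.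

Step 16 (Sonogashira coupling). Oxidative addition may not discriminate fully between the alkenyl iodide and the dienyl bromide, leading to over-coupling. The Z,E-bromodiene may isomerise under palladium or light, and the alkyne may homocouple. The fallback builds the bromodiene only after the palladium step. It sets out from 15 and 22: the same Sonogashira conditions, now with an inert alkyl bromide, should give methyl 4-[(2R,5S)-5-[(3E)-9-bromonon-3-en-1-yn-1-yl]oxolan-2-yl]butanoate F5. Heating with PPh3 in MeCN would give [(6E)-9-[(2S,5R)-5-(4-methoxy-4-oxobutyl)oxolan-2-yl]non-6-en-8-yn-1-yl]triphenylphosphonium bromide F6. Deprotonation with NaN(SiMe3)2 at −78 °C gives the corresponding phosphonium ylide F7, and Wittig reaction with 18 should give methyl 4-[(2R,5S)-5-[(3E,9Z,11E)-12-(tributylstannyl)dodeca-3,9,11-trien-1-yn-1-yl]oxolan-2-yl]butanoate F8. Bromodestannylation with NBS as in step 15 comes back to the route at 27.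

Step 6 (Ohira–Bestmann homologation). Enolisation of the α-alkoxy aldehyde in K2CO3/MeOH may epimerise C8 before the alkyne forms, giving cis-ring material. The fallback is a non-basic olefination followed by rearrangement (Corey–Fuchs). It sets out from 10: CBr4, PPh3 and Et3N in CH2Cl2 at 0 °C should give tert-butyl{4-[(2R,5S)-5-(2,2-dibromoethenyl)oxolan-2-yl]butoxy}dimethylsilane F9. Treatment with n-BuLi (2.1 equiv) in THF at −78 °C gives the lithium acetylide lithium 2-[(2S,5R)-5-[4-(tert-butyldimethylsilyloxy)butyl]oxolan-2-yl]ethyn-1-ide F10, and aqueous quench comes back to the route at 11.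

Further compounds

F1 | step 3 | [(2S,5S)-5-[(benzyloxy)methyl]oxolan-2-yl]methanol | OC[C@@H]1CC[C@@H](COCc2ccccc2)O1
F2 | step 3 | [(2S,5S)-5-[(benzyloxy)methyl]oxolan-2-yl]methyl trifluoromethanesulfonate | FC(F)(F)S(=O)(=O)OC[C@@H]1CC[C@@H](COCc2ccccc2)O1
F3 | step 3 | lithium 3-(tert-butyldimethylsilyloxy)prop-1-yn-1-ide | [Li]C#CCO[Si](C)(C)C(C)(C)C
F4 | step 3 | tert-butyl({4-[(2S,5S)-5-[(benzyloxy)methyl]oxolan-2-yl]but-2-yn-1-yl}oxy)dimethylsilane | CC(C)(C)[Si](C)(C)OCC#CC[C@@H]1CC[C@@H](COCc2ccccc2)O1
F5 | step 16 | methyl 4-[(2R,5S)-5-[(3E)-9-bromonon-3-en-1-yn-1-yl]oxolan-2-yl]butanoate | COC(=O)CCC[C@@H]1CC[C@@H](C#C/C=C/CCCCCBr)O1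
F6 | step 16 | [(6E)-9-[(2S,5R)-5-(4-methoxy-4-oxobutyl)oxolan-2-yl]non-6-en-8-yn-1-yl]triphenylphosphonium bromide | COC(=O)CCC[C@@H]1CC[C@@H](C#C/C=C/CCCCC[P+](c2ccccc2)(c2ccccc2)c2ccccc2)O1.[Br-]
F7 | step 16 | methyl 4-[(2R,5S)-5-[(3E)-9-(triphenyl-λ5-phosphanylidene)non-3-en-1-yn-1-yl]oxolan-2-yl]butanoate | COC(=O)CCC[C@@H]1CC[C@@H](C#C/C=C/CCCCC=P(c2ccccc2)(c2ccccc2)c2ccccc2)O1
F8 | step 16 | methyl 4-[(2R,5S)-5-[(3E,9Z,11E)-12-(tributylstannyl)dodeca-3,9,11-trien-1-yn-1-yl]oxolan-2-yl]butanoate | COC(=O)CCC[C@@H]1CC[C@@H](C#C/C=C/CCCC/C=C\C=C\[Sn](CCCC)(CCCC)CCCC)O1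
F9 | step 6 | tert-butyl{4-[(2R,5S)-5-(2,2-dibromoethenyl)oxolan-2-yl]butoxy}dimethylsilane | CC(C)(C)[Si](C)(C)OCCCC[C@@H]1CC[C@@H](C=C(Br)Br)O1
F10 | step 6 | lithium 2-[(2S,5R)-5-[4-(tert-butyldimethylsilyloxy)butyl]oxolan-2-yl]ethyn-1-ide | CC(C)(C)[Si](C)(C)OCCCC[C@@H]1CC[C@@H](C#C[Li])O1
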